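**Strategy**

- Retrosynthesis: remove the MOM ether; cut ring C at O1–C8a while re-joining the C5 oxygen to the side-chain carbinol carbon (a 6-chromanol at the phenol oxidation level); cut C2–C3 (one formyl carbon); cut C3–C1' (ketone α-arylation).
- This leaves fragment 1 (8-acetyl-6-silyloxy-2,2-dimethylchroman, from 2,5-dihydroxyacetophenone) and fragment 2 (6-bromo-7-MOM-oxy-2,2-dimethylchromene, from 4-bromoresorcinol).
- Forward: the pyran of fragment 1 arises by a propargyl ether Claisen cascade and is then saturated; the pyran of fragment 2 arises by acylation/oxa-Michael closure, reduction and dehydration; α-arylation joins C3–C1'; formylation adds C2; one oxidation opens the chroman and closes ring C; the MOM group is removed last.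
- Enabling feature: ring A is a para-hydroquinone (C5–OH, C8–OH) whose C5 oxygen lies three carbons from the tertiary carbinol on C6, so it is an opened 2,2-dimethyl-6-chromanol; O1 is bonded to C8a, the carbon that is beta to both the C5 carbonyl and the C4 ketone once ring A is a quinone.
- Stereochemistry: the target is achiral; the chromene cis-alkene is held by its ring, the single racemic carbinol centre met on the way (fragment 2) is erased by dehydration, and the enol geometry is lost on ring closure.

Key step: step 12

Remark on the chemistry: compounds 14 and 15 are racemic, and enols 19 and 20 are drawn as the hydrogen-bonded Z forms, which interconvert with their aldehyde tautomers.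

**Route**

Step 1
Reactants: 1 2,5-dihydroxyacetophenone
Product: 2 2-hydroxy-5-(triisopropylsilyloxy)acetophenone
Conditions: iPr3SiCl, imidazole, DMF, 0 °C to rt
Reagents that add atoms: triisopropylsilyl chloride, CC(C)[Si](Cl)(C(C)C)C(C)C
Why: Silyl ether formation should be selective because the 5-OH is the only phenol that is neither hydrogen-bonded to the acetyl group nor flanked by it.

Step 2
Reactants: 2 2-hydroxy-5-(triisopropylsilyloxy)acetophenone; 3 3-chloro-3-methylbut-1-yne
Product: 4 2-(2-methylbut-3-yn-2-yloxy)-5-(triisopropylsilyloxy)acetophenone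
Conditions: DBU, CuCl2 (cat.), MeCN, 0 °C to rt
Reagents that add atoms: none
Why: Copper-catalysed O-propargylation of a phenoxide with a tertiary propargylic chloride is the standard entry to aryl 1,1-dimethylpropargyl ethers, and DBU is strong enough to break the chelate of the one remaining phenol.

Step 3
Reactants: 4 2-(2-methylbut-3-yn-2-yloxy)-5-(triisopropylsilyloxy)acetophenone
Product: 7 8-acetyl-2,2-dimethyl-6-(triisopropylsilyloxy)-2H-chromene, via ortho-allenylphenol 5 (not isolated), via ortho-quinone methide 6 (not isolated)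
Conditions: PhNEt2, 170 °C, argon
Reagents that add atoms: none
Why: Aromatic propargyl Claisen rearrangement to the only ortho carbon that bears hydrogen, then enolisation, 1,5-hydrogen shift and oxa-6π electrocyclisation, should give the 2,2-dimethylchromene in one thermal operation that the silyl ether tolerates.

Step 4
Reactants: 7 8-acetyl-2,2-dimethyl-6-(triisopropylsilyloxy)-2H-chromene
Product: 8 8-acetyl-2,2-dimethyl-6-(triisopropylsilyloxy)chroman (fragment 1)
Conditions: H2 (1 atm), Pd/C, EtOAc, rt
Reagents that add atoms: none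
Why: Heterogeneous catalytic hydrogenation saturates the cis-disubstituted styrene-type alkene far faster than it attacks the aryl ketone or the silyl ether, and it is done here so that only the chromene of fragment 2 remains later.

Step 5
Reactants: 9 4-bromoresorcinol; 10 3,3-dimethylacrylic acid
Product: 12 6-bromo-7-hydroxy-2,2-dimethylchroman-4-one, via dimethylacryloyl bromoresorcinol 11 (not isolated)
Conditions: P2O5 in MeSO3H, 70 °C
Reagents that add atoms: none
Why: Friedel–Crafts acylation at the carbon para to one hydroxyl and ortho to the other (the second para site carries bromine), followed by intramolecular oxa-Michael addition of the ortho phenol, is the usual one-pot route to 7-hydroxy-2,2-dimethylchroman-4-ones.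

Step 6
Reactants: 12 6-bromo-7-hydroxy-2,2-dimethylchroman-4-one
Product: 13 6-bromo-7-(methoxymethoxy)-2,2-dimethylchroman-4-one
Conditions: MOMCl, iPr2NEt, CH2Cl2, 0 °C to rt
Reagents that add atoms: chloromethyl methyl ether, COCCl
Why: O-alkylation of the acidic, unhindered phenol para to the carbonyl is straightforward, and capping it first lets the next step meet a neutral aryl ketone instead of a sluggish vinylogous carboxylate.

Step 7
Reactants: 13 6-bromo-7-(methoxymethoxy)-2,2-dimethylchroman-4-one
Product: 14 rac-6-bromo-7-(methoxymethoxy)-2,2-dimethylchroman-4-ol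
Conditions: NaBH4, MeOH/THF, 0 °C
Reagents that add atoms: none
Why: Borohydride reduction of the aryl ketone leaves the aryl bromide and the acetal alone; the new carbinol centre is formed racemic, which does not matter because the next step removes it.

Step 8
Reactants: 14 rac-6-bromo-7-(methoxymethoxy)-2,2-dimethylchroman-4-ol
Product: 16 6-bromo-7-(methoxymethoxy)-2,2-dimethyl-2H-chromene (fragment 2), via benzylic mesylate 15 (not isolated)
Conditions: MsCl, Et3N (excess), CH2Cl2, 0 to 40 °C
Reagents that add atoms: none
Why: Dehydration by sulfonate formation and base-mediated elimination should be easy because the benzylic position is activated by the ortho ring oxygen and the para MOM-oxy group, and it keeps the acetal away from acid.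

Step 9
Reactants: 8 8-acetyl-2,2-dimethyl-6-(triisopropylsilyloxy)chroman (fragment 1); 16 6-bromo-7-(methoxymethoxy)-2,2-dimethyl-2H-chromene (fragment 2)
Product: 17 1-[2,2-dimethyl-6-(triisopropylsilyloxy)chroman-8-yl]-2-[7-(methoxymethoxy)-2,2-dimethyl-2H-chromen-6-yl]ethanone
Conditions: Pd(OAc)2 (cat.), XPhos, K3PO4, toluene, 90 °C (8 in slight excess)
Reagents that add atoms: none
Why: Palladium-catalysed ketone α-arylation: zerovalent palladium formed from Pd(OAc)2 and XPhos inserts into the C–Br bond, K3PO4 forms the methyl ketone enolate without attacking the silyl ether, and the bulky biaryl phosphine promotes reductive elimination and stops at monoarylation.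

Step 10
Reactants: 17 1-[2,2-dimethyl-6-(triisopropylsilyloxy)chroman-8-yl]-2-[7-(methoxymethoxy)-2,2-dimethyl-2H-chromen-6-yl]ethanone
Product: 18 1-(6-hydroxy-2,2-dimethylchroman-8-yl)-2-[7-(methoxymethoxy)-2,2-dimethyl-2H-chromen-6-yl]ethanone
Conditions: Bu4NF, AcOH, THF, 0 °C
Reagents that add atoms: none
Why: Fluoride cleavage of the aryl silyl ether, buffered with acetic acid so that the air-sensitive para-alkoxyphenoxide is protonated at once, leaves the acetal, ketone and chromene untouched.

Step 11
Reactants: 18 1-(6-hydroxy-2,2-dimethylchroman-8-yl)-2-[7-(methoxymethoxy)-2,2-dimethyl-2H-chromen-6-yl]ethanone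
Product: 19 (Z)-3-hydroxy-1-(6-hydroxy-2,2-dimethylchroman-8-yl)-2-[7-(methoxymethoxy)-2,2-dimethyl-2H-chromen-6-yl]prop-2-en-1-one
Conditions: HCO2Et (excess), NaH (excess), THF, 0 °C to rt; then AcOH/H2O, 0 °C
Reagents that add atoms: ethyl formate, CCOC=O
Why: Crossed Claisen condensation (C-formylation) of the benzylic methylene is driven by the stabilised enolate of the β-keto aldehyde, and the formyl group has no phenol to cyclise onto because the oxygen ortho to the ketone is still the chroman ether and the ring B phenol is an acetal.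

Step 12
Reactants: 19 (Z)-3-hydroxy-1-(6-hydroxy-2,2-dimethylchroman-8-yl)-2-[7-(methoxymethoxy)-2,2-dimethyl-2H-chromen-6-yl]prop-2-en-1-one
Product: 21 2'-O-methoxymethyl derivative of the target, via acylquinone 20 (not isolated)
Conditions: PhI(OAc)2 (1.05 equiv, added in portions), aqueous MeCN, 0 °C, dilute; then aq. Na2S2O4 work-up
Reagents that add atoms: water, O
Why: Proposed new method: two-electron oxidation of the para-alkoxyphenol by trivalent iodine gives a phenoxonium ion that water traps at the ether-bearing carbon, and the hemiketal collapses to 2-acyl-1,4-benzoquinone 20 while releasing the former ring oxygen as the tertiary alcohol; the enol hydroxyl then adds to the quinone CH that is beta to both the ring carbonyl and the side-chain ketone, and enolisation restores the arene as the 5,8-dihydroxychromone. The closest known reaction types are the oxidative opening of 2,2-dialkyl-6-chromanols to 2-(3-hydroxyalkyl)-1,4-benzoquinones and the oxa-Michael closure of 2-(2-hydroxybenzoyl)-1,4-benzoquinones to xanthones; running both in one flask with an enol as the nucleophile is the new part. Ring C closes in the 6-endo-trig mode by O1–C8a bond formation and no other ring is formed, while the chroman ring of fragment 1 is opened. No stereocentre is created. The step needs C–O bond formation at that one quinone carbon and not addition of water or of the tertiary alcohol at the other quinone CH, which the double activation of the site and the six-atom reach of the acidic enol should secure, and it needs the ring B phenol to stay out, which the MOM ether secures; if the enol oxygen captures the phenoxonium ion first, the mixed ketal is hydrolysed by the aqueous medium to the same quinone. Portionwise addition of one equivalent of oxidant in dilute solution should let the intramolecular closure outrun redox exchange between quinone and product, and the dithionite wash returns any over-oxidised material to the hydroquinone.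

Step 13
Reactants: 21 2'-O-methoxymethyl derivative of the target
Product: 22 target
Conditions: 1 M aq. HCl, MeOH, rt, argon
Reagents that add atoms: none
Why: Acid-catalysed acetal exchange with methanol (MOM ether cleavage) at room temperature is milder than what is needed to ionise the tertiary alcohol towards closure onto C5–OH or to add methanol to the chromene, and exclusion of air protects the hydroquinone.

**Compound list**

1 | 2,5-dihydroxyacetophenone | CC(=O)c1cc(O)ccc1O | starting material
2 | 2-hydroxy-5-(triisopropylsilyloxy)acetophenone | CC(=O)c1cc(O[Si](C(C)C)(C(C)C)C(C)C)ccc1O | intermediate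
3 | 3-chloro-3-methylbut-1-yne | CC(C)(Cl)C#C | starting material
4 | 2-(2-methylbut-3-yn-2-yloxy)-5-(triisopropylsilyloxy)acetophenone | CC(=O)c1cc(O[Si](C(C)C)(C(C)C)C(C)C)ccc1OC(C)(C)C#C | intermediate
5 | 2-hydroxy-3-(3-methylbuta-1,2-dienyl)-5-(triisopropylsilyloxy)acetophenone (ortho-allenylphenol) | CC(=O)c1cc(O[Si](C(C)C)(C(C)C)C(C)C)cc(C=C=C(C)C)c1O | intermediate
6 | (6Z)-2-acetyl-6-(3-methylbut-2-en-1-ylidene)-4-(triisopropylsilyloxy)cyclohexa-2,4-dien-1-one (ortho-quinone methide) | CC(=O)C1=CC(O[Si](C(C)C)(C(C)C)C(C)C)=C/C(=C/C=C(C)C)C1=O | intermediate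
7 | 8-acetyl-2,2-dimethyl-6-(triisopropylsilyloxy)-2H-chromene | CC(=O)c1cc(O[Si](C(C)C)(C(C)C)C(C)C)cc2C=CC(C)(C)Oc12 | intermediate
8 | 8-acetyl-2,2-dimethyl-6-(triisopropylsilyloxy)chroman (fragment 1) | CC(=O)c1cc(O[Si](C(C)C)(C(C)C)C(C)C)cc2CCC(C)(C)Oc12 | intermediate
9 | 4-bromoresorcinol | Oc1ccc(Br)c(O)c1 | starting material
10 | 3,3-dimethylacrylic acid | CC(C)=CC(=O)O | starting material
11 | 1-(5-bromo-2,4-dihydroxyphenyl)-3-methylbut-2-en-1-one | CC(C)=CC(=O)c1cc(Br)c(O)cc1O | intermediate
12 | 6-bromo-7-hydroxy-2,2-dimethylchroman-4-one | CC1(C)CC(=O)c2cc(Br)c(O)cc2O1 | intermediate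
13 | 6-bromo-7-(methoxymethoxy)-2,2-dimethylchroman-4-one | COCOc1cc2OC(C)(C)CC(=O)c2cc1Br | intermediate
14 | rac-6-bromo-7-(methoxymethoxy)-2,2-dimethylchroman-4-ol | COCOc1cc2OC(C)(C)CC(O)c2cc1Br | intermediate
15 | rac-6-bromo-7-(methoxymethoxy)-2,2-dimethylchroman-4-yl methanesulfonate | COCOc1cc2OC(C)(C)CC(OS(C)(=O)=O)c2cc1Br | intermediate
16 | 6-bromo-7-(methoxymethoxy)-2,2-dimethyl-2H-chromene (fragment 2) | COCOc1cc2OC(C)(C)C=Cc2cc1Br | intermediate
17 | 1-[2,2-dimethyl-6-(triisopropylsilyloxy)chroman-8-yl]-2-[7-(methoxymethoxy)-2,2-dimethyl-2H-chromen-6-yl]ethanone | CC1(C)CCc2cc(O[Si](C(C)C)(C(C)C)C(C)C)cc(C(=O)Cc3cc4C=CC(C)(C)Oc4cc3OCOC)c2O1 | intermediate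
18 | 1-(6-hydroxy-2,2-dimethylchroman-8-yl)-2-[7-(methoxymethoxy)-2,2-dimethyl-2H-chromen-6-yl]ethanone | CC1(C)CCc2cc(O)cc(C(=O)Cc3cc4C=CC(C)(C)Oc4cc3OCOC)c2O1 | intermediate
19 | (Z)-3-hydroxy-1-(6-hydroxy-2,2-dimethylchroman-8-yl)-2-[7-(methoxymethoxy)-2,2-dimethyl-2H-chromen-6-yl]prop-2-en-1-one | CC1(C)CCc2cc(O)cc(C(=O)/C(=C\O)c3cc4C=CC(C)(C)Oc4cc3OCOC)c2O1 | intermediate
20 | 2-{(Z)-3-hydroxy-2-[7-(methoxymethoxy)-2,2-dimethyl-2H-chromen-6-yl]acryloyl}-6-(3-hydroxy-3-methylbutyl)-1,4-benzoquinone | CC(C)(O)CCC1=CC(=O)C=C(C(=O)/C(=C\O)c2cc3C=CC(C)(C)Oc3cc2OCOC)C1=O | intermediate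
21 | 5,8-dihydroxy-6-(3-hydroxy-3-methylbutyl)-3-[7-(methoxymethoxy)-2,2-dimethyl-2H-chromen-6-yl]-4H-chromen-4-one | CC(C)(O)CCc1cc(O)c2occ(-c3cc4c(cc3OCOC)OC(C)(C)C=C4)c(=O)c2c1O | intermediate
22 | 5,8-dihydroxy-3-(7-hydroxy-2,2-dimethyl-2H-chromen-6-yl)-6-(3-hydroxy-3-methylbutyl)-4H-chromen-4-one | CC(C)(O)CCc1cc(O)c2occ(-c3cc4c(cc3O)OC(C)(C)C=C4)c(=O)c2c1O | target

**Step count**

Total: 13 steps. Longest linear sequence: 9 steps (steps 1–4, then 9–13; the branch through steps 5–8 is equally long).

**Steps most likely to fail**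

Step 12 (key step). The likely failures are these:
- redox exchange between acylquinone 20 and the hydroquinone product, which would give a ring-opened hydroquinone able to close the pyranone onto the C5 oxygen;
- capture of the quinone by water or by the released tertiary alcohol;
- oxidation of the enol by the iodine reagent.

The fallback uses only known reaction types: the C8a oxygen is installed before the isoflavone is assembled, ring C is closed conventionally, and the chroman is opened last by an oxidation that has no second task. It sets out from chroman 8 and bromochromene 16 and comes back at 21.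
- Ketone-directed ortho C–H hydroxylation of 8 (Pd(OCOCF3)2 cat., PhI(OCOCF3)2, 1,2-dichloroethane, 80 °C; the only C–H ortho to the acetyl group is C7) should give 8-acetyl-7-hydroxy-2,2-dimethyl-6-(triisopropylsilyloxy)chroman F1.
- Condensation with Me2NCH(OMe)2 should give the (E)-enaminone F2, and iodine should close it to the 3-iodochromone with the dihydropyran fused at C5–C6 and the silyl ether on C8, F3.
- Miyaura borylation of 16 (B2pin2, PdCl2(dppf), KOAc, dioxane) should give the pinacol boronate of fragment 2, F4.
- Suzuki–Miyaura coupling of F3 with F4 (PdCl2(dppf), K3PO4, DMF) should give the pyrano-fused 8-silyloxy isoflavone F5.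
- Bu4NF/AcOH should free the C8 phenol of the pyrano-fused isoflavone, F6.
- PhI(OAc)2 in aqueous MeCN should open this 6-chromanol-type ring to the chromone-5,8-quinone carrying the free tertiary alcohol, F7, and Na2S2O4 should reduce F7 to 21.

Step 9. The likely failures are slow oxidative addition into the hindered, electron-rich bromide, loss of bromine by reduction, a second arylation of the more acidic product, Heck-type consumption of the chromene, and loss of the silyl ether in hot base. The fallback replaces enolate arylation by a cross-coupling at an sp2 carbon that already carries C2. It sets out from 8 and 16, comes back at 19, and bypasses steps 10 and 11.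
- Heating 8 with Me2NCH(OMe)2 should give the (E)-enaminone of fragment 1, F8.
- N-iodosuccinimide in CH2Cl2 should iodinate its α-carbon to the (Z)-α-iodoenaminone F9.
- Suzuki–Miyaura coupling of F9 with the pinacol boronate F4 (made from 16 as described for the first fallback; Pd(PPh3)4, K3PO4, dioxane/H2O) should give the α-aryl enaminone F10.
- Mild aqueous acetic acid in THF should hydrolyse the vinylogous amide to the silyl-protected hydroxymethylene ketone F11.
- Bu4NF/AcOH should then give 19.

Step 11. The likely failures are incomplete formylation of the hindered methylene in the presence of the phenoxide, O-formylation, and retro-Claisen loss of the formyl group on work-up. The fallback avoids strong base and sets out from 18 and comes back at 19.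
- Aminomethylenation of 18 with t-BuOCH(NMe2)2 in toluene at 80 °C (a reagent that does not methylate the phenol) should give the phenolic α-aryl enaminone F12.
- Hydrolysis with aqueous acetic acid in THF should give 19.

**Further compounds**

F1 | step 12 | 8-acetyl-7-hydroxy-2,2-dimethyl-6-(triisopropylsilyloxy)chroman | CC(=O)c1c(O)c(O[Si](C(C)C)(C(C)C)C(C)C)cc2CCC(C)(C)Oc12
F2 | step 12 | (E)-3-(dimethylamino)-1-[7-hydroxy-2,2-dimethyl-6-(triisopropylsilyloxy)chroman-8-yl]prop-2-en-1-one | CN(C)/C=C/C(=O)c1c(O)c(O[Si](C(C)C)(C(C)C)C(C)C)cc2CCC(C)(C)Oc12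
F3 | step 12 | 3-iodo-8-(triisopropylsilyloxy)chromone with a 2,2-dimethyl-3,4-dihydro-2H-pyran ring fused at C5–C6 (ring oxygen on C5) | CC1(C)CCc2cc(O[Si](C(C)C)(C(C)C)C(C)C)c3occ(I)c(=O)c3c2O1
F4 | step 12 | 2-[7-(methoxymethoxy)-2,2-dimethyl-2H-chromen-6-yl]-4,4,5,5-tetramethyl-1,3,2-dioxaborolane | COCOc1cc2OC(C)(C)C=Cc2cc1B1OC(C)(C)C(C)(C)O1
F5 | step 12 | 3-[7-(methoxymethoxy)-2,2-dimethyl-2H-chromen-6-yl]-8-(triisopropylsilyloxy)chromone with a 2,2-dimethyl-3,4-dihydro-2H-pyran ring fused at C5–C6 (ring oxygen on C5) | CC1(C)CCc2cc(O[Si](C(C)C)(C(C)C)C(C)C)c3occ(-c4cc5C=CC(C)(C)Oc5cc4OCOC)c(=O)c3c2O1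
F6 | step 12 | 8-hydroxy-3-[7-(methoxymethoxy)-2,2-dimethyl-2H-chromen-6-yl]chromone with a 2,2-dimethyl-3,4-dihydro-2H-pyran ring fused at C5–C6 (ring oxygen on C5) | CC1(C)CCc2cc(O)c3occ(-c4cc5C=CC(C)(C)Oc5cc4OCOC)c(=O)c3c2O1
F7 | step 12 | 6-(3-hydroxy-3-methylbutyl)-3-[7-(methoxymethoxy)-2,2-dimethyl-2H-chromen-6-yl]-4H-chromene-4,5,8-trione (chromone-5,8-quinone) | CC(C)(O)CCC1=CC(=O)C2=C(C1=O)C(=O)C(=CO2)c1cc2C=CC(C)(C)Oc2cc1OCOC
F8 | step 9 | (E)-3-(dimethylamino)-1-[2,2-dimethyl-6-(triisopropylsilyloxy)chroman-8-yl]prop-2-en-1-one | CN(C)/C=C/C(=O)c1cc(O[Si](C(C)C)(C(C)C)C(C)C)cc2CCC(C)(C)Oc12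
F9 | step 9 | (Z)-3-(dimethylamino)-2-iodo-1-[2,2-dimethyl-6-(triisopropylsilyloxy)chroman-8-yl]prop-2-en-1-one | CN(C)/C=C(\I)C(=O)c1cc(O[Si](C(C)C)(C(C)C)C(C)C)cc2CCC(C)(C)Oc12
F10 | step 9 | (E)-3-(dimethylamino)-1-[2,2-dimethyl-6-(triisopropylsilyloxy)chroman-8-yl]-2-[7-(methoxymethoxy)-2,2-dimethyl-2H-chromen-6-yl]prop-2-en-1-one | CN(C)/C=C(\c1cc2C=CC(C)(C)Oc2cc1OCOC)C(=O)c1cc(O[Si](C(C)C)(C(C)C)C(C)C)cc2CCC(C)(C)Oc12
F11 | step 9 | (Z)-3-hydroxy-1-[2,2-dimethyl-6-(triisopropylsilyloxy)chroman-8-yl]-2-[7-(methoxymethoxy)-2,2-dimethyl-2H-chromen-6-yl]prop-2-en-1-one | CC1(C)CCc2cc(O[Si](C(C)C)(C(C)C)C(C)C)cc(C(=O)/C(=C\O)c3cc4C=CC(C)(C)Oc4cc3OCOC)c2O1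
F12 | step 11 | (E)-3-(dimethylamino)-1-(6-hydroxy-2,2-dimethylchroman-8-yl)-2-[7-(methoxymethoxy)-2,2-dimethyl-2H-chromen-6-yl]prop-2-en-1-one | CN(C)/C=C(\c1cc2C=CC(C)(C)Oc2cc1OCOC)C(=O)c1cc(O)cc2CCC(C)(C)Oc12
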